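The target hides a mirror plane through C2 and C7: C4/C10 carry the methyls, C5/C9 and C6/C8 the oxygens. The cyclodecane is therefore never closed as such. A temporary C5=C9 bond folds it into a 5–7 bicycle. A (4+3) cycloaddition of an oxyallyl cation (C1–C2–C3) onto the meso cyclopenta[c]furan 12 builds this bicycle in one operation. It forms bonds C1–C10 and C3–C4, puts all ten ring carbons in place, and sets the furan oxygen (future 10-OH) relative to C6–C8. A chiral lithium amide then opens the oxygen bridge on one side only, which fixes the absolute configuration. Ozonolysis of C5=C9 releases the ten-membered ring.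

Key step: step 7

Remark: locants C1–C15 are germacrane numbers (ring C1–C10; C2 carbinol, C4 CHMe, C5 ketone, C6 and C9 acyloxy carbons, C7 branch point, C8 lactone carbinol, C10 tertiary carbinol; C11–C13 methylene lactone; C14 on C10; C15 on C4); 30 is taken as the open hydroxy ketone drawn, its 2,5-hemiketal 29 being a tautomer; the sense of induction in step 8 is to be established on the first run, and both enantiomers of the amine are equally available.

Step 1
Reactants: 1 methyl 4-chloro-4-oxobutanoate; 2 propyne
Product: 3 methyl 4-oxohept-5-ynoate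
Conditions: PdCl2(PPh3)2 (cat.), CuI (cat.), Et3N, THF, 0 °C to rt
Reagents that add atoms: none
Why: Acyl Sonogashira coupling of an acid chloride with a terminal alkyne gives the ynone directly and leaves the methyl ester untouched; no stereocentre is formed.

Step 2
Reactants: 3 methyl 4-oxohept-5-ynoate; 4 but-2-ynal
Product: 6 rac-methyl (3R*,4R*)-3-(but-2-ynoyl)-4-hydroxyhept-5-ynoate (7,8-syn aldol), via boron enolate 5 (not isolated)
Conditions: n-Bu2BOTf, i-Pr2NEt, CH2Cl2, −78 °C; 4, −78 to 0 °C; MeOH, pH 7 buffer, H2O2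
Reagents that add atoms: none
Why: Boron-mediated aldol reaction: the ketone can enolise only towards C7, n-Bu2BOTf/i-Pr2NEt gives the (Z)-enolate 5, and its Zimmerman–Traxler chair should deliver the 7,8-syn aldol (racemic, which is harmless because the next step leads to a meso compound).

Step 3
Reactants: 6 rac-syn aldol
Product: 7 meso-methyl 4-hydroxy-3-(1-hydroxybut-2-ynyl)hept-5-ynoate (6S,8R; all-syn C6–C7–C8)
Conditions: Et2BOMe, THF/MeOH 4:1, −78 °C; NaBH4; MeOH azeotrope at or below rt
Reagents that add atoms: none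
Why: Narasaka–Prasad reduction: hydride adds axially to the six-membered boron chelate of the β-hydroxy ynone and sets C6 1,3-syn to C8, so that both enantiomers of 6 converge on one achiral all-syn diol.

Step 4
Reactants: 7 meso diol
Product: 8 meso bis(isobutyrate) of 7 (6S,8R)
Conditions: i-PrCOCl, pyridine, DMAP (cat.), CH2Cl2, 0 °C to rt, on crude 7
Reagents that add atoms: isobutyryl chloride CC(C)C(=O)Cl
Why: DMAP-catalysed esterification of both propargylic alcohols, run on the crude diol to outrun γ-lactonisation, installs the two isobutyrates of the target at once without touching a stereocentre.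

Step 5
Reactants: 8 meso diyne bis(isobutyrate)
Product: 9 meso-methyl 2-[3,4-diethylidene-2,5-bis(isobutyryloxy)cyclopentyl]acetate (acyloxy groups cis to each other and trans to the CH2CO2Me arm; both methyls outside and both vinylic H inside the s-cis diene; Z,Z by CIP)
Conditions: [Rh(cod)2]OTf (cat.), rac-BINAP (cat.), H2 (1 atm), ClCH2CH2Cl, 25 °C
Reagents that add atoms: none
Why: Rhodium-catalysed hydrogen-mediated reductive cyclisation of a 1,6-diyne (oxidative coupling of the two alkynes on Rh, then hydrogenolysis of both C–Rh bonds) closes the cyclopentane at C5–C9 and, being a cis addition at each alkyne, places both new hydrogens inside the diene.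

Step 6
Reactants: 9 meso diene
Product: 12 meso-methyl 2-[1,3-dimethyl-4,6-bis(isobutyryloxy)-5,6-dihydro-4H-cyclopenta[c]furan-5-yl]acetate (4,6-cis; 5-trans to both), via endoperoxide 10 (not isolated), via hydroxy enone 11 (not isolated)
Conditions: O2, tetraphenylporphyrin (cat.), hν, CH2Cl2, −20 °C; Et3N (cat.), 0 °C to rt; PPTS (cat.), 4 Å MS
Reagents that add atoms: dioxygen O=O
Why: Singlet oxygen adds to the locked s-cis diene in a (4+2) cycloaddition, amine-induced Kornblum–DeLaMare rearrangement of 10 gives the cis-γ-hydroxy enone 11, and acid-catalysed cyclodehydration aromatises it to the furan, which erases the transient centres at C4 and C10 and keeps the mirror plane.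

Step 7
Reactants: 12 meso cyclopenta[c]furan; 13 1,1,3,3-tetrabromoacetone
Product: 15 meso (4R,6S,8R,10S) oxa-bridged hydroazulenone (1,5-dimethyl-8-oxabicyclo[3.2.1]oct-6-en-3-one whose C6=C7 bond is C5=C9 of the fused cyclopentane; oxygen bridge syn to both isobutyrates), via dibromo cycloadduct 14 (not isolated)
Conditions: Zn–Ag couple, THF, −10 °C to rt; then Zn–Cu couple, NH4Cl, MeOH, rt
Reagents that add atoms: none
Why: Zinc reduces 13 to the 1,3-dibromo-2-oxyallyl cation, a 2π three-carbon electrophile that adds across the 4π termini C4 and C10 of the furan in an oxyallyl (4+3) cycloaddition, a reaction type well established for 2,5-dimethylfuran, either concertedly or by fast stepwise closure. The seven-membered ring C1–C2–C3–C4–C5–C9–C10 is closed intermolecularly by suprafacial bonding at both furan α-carbons, which at the same time turns the furan oxygen into the C4–O–C10 bridge; substitution instead of cycloaddition is blocked because both α-positions carry methyl. The new stereocentres C4 and C10 are tied to each other by the bridge and are set relative to C6–C8 by the face of attack: the two isobutyrates that flank the furan stand on one face, so the cation should come from the other, which puts the bridge oxygen (future 10-OH) syn to O6 and O8 as in the target. The selectivities needed are this facial one and cycloaddition over ionisation of the furylic esters; the low temperature and the weakly Lewis acidic zinc medium should secure them. Zn–Cu then removes both C–Br bonds of 14 and restores the mirror plane.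

Step 8
Reactants: 15 meso oxa-bridged ketone
Product: 17 (10S)-10-hydroxy dienone (bicyclo[5.3.0]deca-3,5(9)-dien-2-one core; C6 C7 C8 C10 configured as in 30), via lithium enolate 16 (not isolated)
Conditions: the enantiomer of C2-symmetric bis(1-phenylethyl)amine·HCl that gives (10S)-17, n-BuLi (2 equiv), THF, −78 °C; 15, −78 °C, then to −20 °C; AcOH
Reagents that add atoms: none
Why: Enantiotopic-group-selective deprotonation of a meso 8-oxabicyclo[3.2.1]octan-3-one by a C2-symmetric chiral lithium amide should take the axial proton at C3 rather than at C1, and on warming the enolate 16 expels the β-oxygen (E1cB) by breaking C4–O only, so that the oxygen stays on C10 with its configuration and all stereocentres become absolute.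

Step 9
Reactants: 17 hydroxy dienone
Product: 18 (3Z)-10-hydroxycyclodec-3-ene-2,5,9-trione (6,8-bis(isobutyrate); 7-CH2CO2Me)
Conditions: O3, CH2Cl2, −78 °C (Sudan III end point); Me2S
Reagents that add atoms: ozone [O-][O+]=O
Why: Ozonolysis with reductive work-up attacks the electron-richer tetrasubstituted γ,δ-double bond C5=C9 of the dienone in preference to the enone bond C3=C4 (as in sorbate-type dienes) and thereby turns the 5–7 bicycle into the cyclodecane; no stereocentre is touched.

Step 10
Reactants: 18 cyclodecene trione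
Product: 20 2,5-epoxy-bridged dihydrofuran hemiketal (2R; 5-OH; C3=C4; 9-ketone; free 10-OH), via open hydroxy enone 19 (not isolated)
Conditions: Et2BOMe, THF/MeOH 4:1, −78 °C; NaBH4 (1 equiv)
Reagents that add atoms: none
Why: Narasaka–Prasad reduction: boron ties the free 10-OH to the C2 carbonyl, the only ketone flanked by CH2 and CH, so that hydride should reduce it 1,2 and 1,3-syn to C10 (2R), and the (Z)-γ-hydroxy enone 19 closes at once to the hemiketal, in which C1 and C6 must be cis on the dihydrofuran.

Step 11
Reactants: 20 hemiketal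
Product: 21 5,10-bis(triethylsilyl) ether of 20
Conditions: Et3SiOTf, 2,6-lutidine, CH2Cl2, −78 to 0 °C
Reagents that add atoms: triethylsilyl triflate CC[Si](CC)(CC)OS(=O)(=O)C(F)(F)F
Why: Silylation with a silyl triflate and a hindered pyridine caps the tertiary 10-OH and locks the hemiketal as a silyl ketal, which masks 2-OH and the C5 ketone in one group; aromatisation is disfavoured because it would give a strained [6](2,5)furanophane.

Step 12
Reactants: 21 dihydrofuran silyl ketal
Product: 22 (4S)-tetrahydrofuran silyl ketal (4-methyl endo; H-4 syn to the oxygen bridge)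
Conditions: H2 (1 atm), Rh/Al2O3, EtOAc, rt
Reagents that add atoms: none
Why: Heterogeneous hydrogenation can reach the trisubstituted C3=C4 bond of the 11-oxabicyclo[6.2.1]undecene only from the exo face next to the oxygen bridge, since the six-carbon bridge covers the endo face, which puts H-4 syn to the bridge (4S); rhodium is chosen to avoid allylic C–O hydrogenolysis.

Step 13
Reactants: 22 9-ketone
Product: 23 (9S)-9-alcohol
Conditions: NaBH4, THF/MeOH, −40 °C
Reagents that add atoms: none
Why: Borohydride reduction under polar Felkin–Anh (Cornforth) control: the carbonyl oxygen turns away from the two flanking C–O bonds (8-OCOi-Pr and 10-OSiEt3, both on the same side) and hydride enters from the ring periphery, which should give the 8,9-syn-9,10-syn triad; it is the only ketone left unmasked.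

Step 14
Reactants: 23 9-alcohol
Product: 25 trans-fused 8,12-lactone with 6- and 9-isobutyrates, via 8-hydroxy 9-isobutyrate 24 (not isolated)
Conditions: DBU (cat.), toluene, 60 °C
Reagents that add atoms: none
Why: Base-catalysed 1,2-acyl migration moves the isobutyrate from O8 to the neighbouring O9 through a five-membered orthoester, and the freed 8-OH is drained irreversibly by γ-lactonisation onto the methyl ester, so that 6-O-acyl, 9-O-acyl and the lactone emerge without differentiating protecting groups.

Step 15
Reactants: 25 lactone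
Product: 28 α-methylene lactone bis(triethylsilyl) ether, via Mannich base 26 (not isolated), via ammonium iodide 27 (not isolated)
Conditions: LDA, THF, −78 °C; CH2=NMe2+ I−, −78 °C to rt; MeI, CH2Cl2; aq NaHCO3
Reagents that add atoms: N,N-dimethylmethyleneiminium iodide C=[N+](C)C.[I-]; iodomethane CI
Why: α-Methylenation of a γ-butyrolactone by the Mannich route (lithium enolate, Eschenmoser's salt, N-methylation, Hofmann-type elimination): the lactone CH2 is the most acidic and least hindered C–H, because all ketones are masked and the isobutyrates offer only tertiary α-hydrogens.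

Step 16
Reactants: 28 bis(triethylsilyl) ether
Product: 30 target, via hemiketal 29 (not isolated)
Conditions: HF·pyridine, pyridine/THF, 0 °C to rt
Reagents that add atoms: none
Why: Fluoride-mediated cleavage of both Si–O bonds under buffered acidic conditions frees 10-OH and the hemiketal 29, which opens to the 2-hydroxy-5-ketone without a base that could epimerise C4 or add to the methylene lactone.

Compound list
1 | methyl 4-chloro-4-oxobutanoate | COC(=O)CCC(=O)Cl | starting material
2 | propyne | CC#C | starting material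
3 | methyl 4-oxohept-5-ynoate | COC(=O)CCC(=O)C#CC | intermediate
4 | but-2-ynal | CC#CC=O | starting material
5 | (Z)-dibutylboron enolate of 3 | COC(=O)C/C=C(\OB(CCCC)CCCC)C#CC | intermediate
6 | rac-methyl (3R*,4R*)-3-(but-2-ynoyl)-4-hydroxyhept-5-ynoate (one enantiomer drawn) | COC(=O)C[C@@H](C(=O)C#CC)[C@@H](O)C#CC | intermediate
7 | meso all-syn diyne diol | COC(=O)C[C@@H]([C@H](O)C#CC)[C@@H](O)C#CC | intermediate
8 | meso diyne bis(isobutyrate) | COC(=O)C[C@@H]([C@H](OC(=O)C(C)C)C#CC)[C@@H](OC(=O)C(C)C)C#CC | intermediate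
9 | meso 1,2-diethylidenecyclopentane | COC(=O)C[C@H]1[C@H](OC(=O)C(C)C)/C(=C\C)/C(=C/C)[C@@H]1OC(=O)C(C)C | intermediate
10 | 4,10-endoperoxide | COC(=O)C[C@H]1[C@H](OC(=O)C(C)C)C2=C([C@@H]1OC(=O)C(C)C)[C@H](C)OO[C@@H]2C | intermediate
11 | cis-γ-hydroxy enone (racemic, one enantiomer drawn) | COC(=O)C[C@H]1[C@H](OC(=O)C(C)C)C(C(C)=O)=C([C@@H]1OC(=O)C(C)C)[C@H](C)O | intermediate
12 | meso cyclopenta[c]furan | COC(=O)C[C@H]1[C@H](OC(=O)C(C)C)c2c(C)oc(C)c2[C@@H]1OC(=O)C(C)C | intermediate
13 | 1,1,3,3-tetrabromoacetone | BrC(Br)C(=O)C(Br)Br | starting material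
14 | 1,3-dibromo cycloadduct (bromide epimers) | COC(=O)C[C@H]1[C@H](OC(=O)C(C)C)C2=C([C@@H]1OC(=O)C(C)C)[C@]3(C)C(Br)C(=O)C(Br)[C@@]2(C)O3 | intermediate
15 | meso oxa-bridged hydroazulenone | COC(=O)C[C@H]1[C@H](OC(=O)C(C)C)C2=C([C@@H]1OC(=O)C(C)C)[C@]3(C)CC(=O)C[C@@]2(C)O3 | intermediate
16 | lithium C2=C3 enolate of 15 | COC(=O)C[C@H]1[C@H](OC(=O)C(C)C)C2=C([C@@H]1OC(=O)C(C)C)[C@]3(C)CC([O-])=C[C@@]2(C)O3.[Li+] | intermediate
17 | 10-hydroxy dienone | COC(=O)C[C@H]1[C@H](OC(=O)C(C)C)C2=C([C@@H]1OC(=O)C(C)C)[C@@](C)(O)CC(=O)C=C2C | intermediate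
18 | (3Z)-cyclodecene-2,5,9-trione | COC(=O)C[C@H]1[C@H](OC(=O)C(C)C)C(=O)/C(C)=C\C(=O)C[C@](C)(O)C(=O)[C@@H]1OC(=O)C(C)C | intermediate
19 | open (2R)-hydroxy enone | COC(=O)C[C@H]1[C@H](OC(=O)C(C)C)C(=O)/C(C)=C\[C@H](O)C[C@](C)(O)C(=O)[C@@H]1OC(=O)C(C)C | intermediate
20 | dihydrofuran hemiketal | COC(=O)C[C@H]1[C@H](OC(=O)C(C)C)[C@]2(O)O[C@@H](C=C2C)C[C@](C)(O)C(=O)[C@@H]1OC(=O)C(C)C | intermediate
21 | bis(triethylsilyl) dihydrofuran ketal | COC(=O)C[C@H]1[C@H](OC(=O)C(C)C)[C@]2(O[Si](CC)(CC)CC)O[C@@H](C=C2C)C[C@](C)(O[Si](CC)(CC)CC)C(=O)[C@@H]1OC(=O)C(C)C | intermediate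
22 | (4S)-tetrahydrofuran ketal 9-ketone | COC(=O)C[C@H]1[C@H](OC(=O)C(C)C)[C@]2(O[Si](CC)(CC)CC)O[C@@H](C[C@@H]2C)C[C@](C)(O[Si](CC)(CC)CC)C(=O)[C@@H]1OC(=O)C(C)C | intermediate
23 | (9S)-alcohol | COC(=O)C[C@H]1[C@H](OC(=O)C(C)C)[C@]2(O[Si](CC)(CC)CC)O[C@@H](C[C@@H]2C)C[C@](C)(O[Si](CC)(CC)CC)[C@@H](O)[C@@H]1OC(=O)C(C)C | intermediate
24 | 8-hydroxy 9-isobutyrate | COC(=O)C[C@H]1[C@H](OC(=O)C(C)C)[C@]2(O[Si](CC)(CC)CC)O[C@@H](C[C@@H]2C)C[C@](C)(O[Si](CC)(CC)CC)[C@@H](OC(=O)C(C)C)[C@@H]1O | intermediate
25 | 8,12-lactone | O=C1C[C@H]2[C@H](OC(=O)C(C)C)[C@]3(O[Si](CC)(CC)CC)O[C@@H](C[C@@H]3C)C[C@](C)(O[Si](CC)(CC)CC)[C@@H](OC(=O)C(C)C)[C@@H]2O1 | intermediate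
26 | 11-(dimethylaminomethyl) lactone (C11 epimers) | O=C1C(CN(C)C)[C@H]2[C@H](OC(=O)C(C)C)[C@]3(O[Si](CC)(CC)CC)O[C@@H](C[C@@H]3C)C[C@](C)(O[Si](CC)(CC)CC)[C@@H](OC(=O)C(C)C)[C@@H]2O1 | intermediate
27 | trimethylammonium iodide of 26 | O=C1C(C[N+](C)(C)C)[C@H]2[C@H](OC(=O)C(C)C)[C@]3(O[Si](CC)(CC)CC)O[C@@H](C[C@@H]3C)C[C@](C)(O[Si](CC)(CC)CC)[C@@H](OC(=O)C(C)C)[C@@H]2O1.[I-] | intermediate
28 | α-methylene lactone bis(triethylsilyl) ether | C=C1C(=O)O[C@@H]2[C@@H]1[C@H](OC(=O)C(C)C)[C@]3(O[Si](CC)(CC)CC)O[C@@H](C[C@@H]3C)C[C@](C)(O[Si](CC)(CC)CC)[C@H]2OC(=O)C(C)C | intermediate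
29 | 2,5-hemiketal tautomer of 30 | C=C1C(=O)O[C@@H]2[C@@H]1[C@H](OC(=O)C(C)C)[C@]3(O)O[C@@H](C[C@@H]3C)C[C@](C)(O)[C@H]2OC(=O)C(C)C | intermediate
30 | target (2S,4S,6S,7R,8R,9S,10S) | C=C1C(=O)O[C@@H]2[C@@H]1[C@H](OC(=O)C(C)C)C(=O)[C@@H](C)C[C@H](O)C[C@](C)(O)[C@H]2OC(=O)C(C)C | target

Total step count: 16. Longest linear sequence: 16 (from 1).

Steps most likely to fail

Step 8. The amide may discriminate poorly between the enantiotopic protons next to the methyl-bearing bridgeheads. The enolate may resist elimination, or the product may lose the C10 oxygen as well and aromatise to a tropone. The tertiary alkoxide may also pick up the neighbouring isobutyrate. The fallback moves the enantio-determining event into the cycloaddition and generates the enolate reductively. It sets out from 12. The chiral reagent is 3-methoxy-3-(1-phenylethoxy)-2-(triethylsilyloxy)prop-1-ene (auxiliary enantiomer matched to the required configuration of F3), ionised with catalytic TMSOTf in CH2Cl2 at −95 °C. Its auxiliary-controlled (4+3) cycloaddition with 12 should give the 3-(1-phenylethoxy) oxa-bridged ketone F3. SmI2 in THF without a proton source cleaves the α-C–O bond to the auxiliary, which gives the C2=C3 samarium enolate regiospecifically. This enolate undergoes the same E1cB opening on warming, and the route is rejoined at 17.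

Step 10. Hydride may add in a conjugate sense to the enedione, or at C9 through a five-membered chelate. The free 10-OH may close onto C3, or the facial selectivity may be poor. The fallback reduces first and cleaves afterwards, and it sets out from 17, where C2 is the only ketone.
- Narasaka–Prasad reduction gives the syn diene diol F4.
- TESCl/imidazole silylates only the secondary allylic alcohol and gives the 2-O-triethylsilyl ether F5.
- VO(acac)2/t-BuOOH epoxidation, directed by the tertiary allylic 10-OH, gives the 5,9-epoxide F6.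
- Periodic acid in wet THF opens and cleaves the epoxide to the 2-O-triethylsilyl cyclodecene dione F7.
- HF·pyridine frees the alcohol, which closes and rejoins the route at 20.

Step 7. Zinc salts may ionise the furylic esters. The cation may approach from the ester-bearing face, or it may bond once and lose a proton instead of closing the ring. The fallback replaces the cation by a neutral carbenoid and sets out from 12.
- Rh2(OAc)4-catalysed cyclopropanation of the C4=C5 furan bond uses allyl 2-diazo-3-(tert-butyldimethylsilyloxy)but-3-enoate. It is followed in situ by Cope rearrangement of the cis-divinylcyclopropane, a formal (4+3), and gives the bicyclic silyl enol ether ester F1.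
- HF·Et3N gives the allyl β-keto ester F2.
- Pd(PPh3)4 with HCO2H/Et3N effects decarboxylative deallylation and rejoins the route at 15.

Further compounds
F1 | step 7 | bicyclic silyl enol ether ester (racemic, one enantiomer drawn) | COC(=O)C[C@H]1[C@H](OC(=O)C(C)C)C2=C([C@@H]1OC(=O)C(C)C)[C@]3(C)CC(O[Si](C)(C)C(C)(C)C)=C(C(=O)OCC=C)[C@@]2(C)O3
F2 | step 7 | allyl β-keto ester (C3 epimers) | COC(=O)C[C@H]1[C@H](OC(=O)C(C)C)C2=C([C@@H]1OC(=O)C(C)C)[C@]3(C)CC(=O)C(C(=O)OCC=C)[C@@]2(C)O3
F3 | step 8 | 3-(1-phenylethoxy) oxa-bridged ketone (alkoxy group equatorial; the SMILES omits the configuration of the auxiliary) | COC(=O)C[C@H]1[C@H](OC(=O)C(C)C)C2=C([C@@H]1OC(=O)C(C)C)[C@]3(C)CC(=O)[C@H](OC(C)c4ccccc4)[C@@]2(C)O3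
F4 | step 10 | syn diene diol | COC(=O)C[C@H]1[C@H](OC(=O)C(C)C)C2=C([C@@H]1OC(=O)C(C)C)[C@@](C)(O)C[C@@H](O)C=C2C
F5 | step 10 | 2-O-triethylsilyl ether | COC(=O)C[C@H]1[C@H](OC(=O)C(C)C)C2=C([C@@H]1OC(=O)C(C)C)[C@@](C)(O)C[C@@H](O[Si](CC)(CC)CC)C=C2C
F6 | step 10 | 5,9-epoxide (syn to 10-OH) | COC(=O)C[C@H]1[C@H](OC(=O)C(C)C)[C@]23O[C@@]2([C@@H]1OC(=O)C(C)C)[C@@](C)(O)C[C@@H](O[Si](CC)(CC)CC)C=C3C
F7 | step 10 | 2-O-triethylsilyl cyclodecene dione | COC(=O)C[C@H]1[C@H](OC(=O)C(C)C)C(=O)/C(C)=C\[C@H](O[Si](CC)(CC)CC)C[C@](C)(O)C(=O)[C@@H]1OC(=O)C(C)C
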